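**What stays put.** Through each run so far the left-handed product climbs and flattens, yet the right-handed product per left-handed product shows no drift beyond the scatter.

| setting | grey | violet | blue | Tuesday's | Friday's |
|---|---|---|---|---|---|
| left-handed substrate | 0.79 M | 0.79 M | 0.79 M | 0.79 M | 0.79 M |
| right-handed substrate | 0.79 M | 0.79 M | 0.79 M | 0.79 M | 0.79 M |
| partner | 0.869 M | 0.869 M | 0.869 M | 0.869 M | 0.869 M |
| free catalyst | 35 mM | 35 mM | 35 mM | 35 mM | 35 mM |
| impurity | 21 mM | 37 mM | 59 mM | 20 mM | 60 mM |
| temperature | 55 °C | 70 °C | 55 °C | 70 °C | 70 °C |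
| remark | run made earlier | run made earlier | run made earlier |  |  |
| time |  |  |  | 30 min | 50 min |

| run | time / min | left-handed product / % | right-handed product / % |
|---|---|---|---|
| grey | 4.00 | 5.1 | 0.3 |
| grey | 10.0 | 10.4 | 0.7 |
| grey | 20.0 | 15.5 | 0.1 |
| grey | 30.0 | 17.7 | 0.4 |
| grey | 40.0 | 18.6 | 0.3 |
| violet | 2.00 | 6.6 | 0.3 |
| violet | 5.00 | 9.7 | 0.5 |
| violet | 10.0 | 11.5 | 0.4 |
| violet | 15.0 | 11.7 | 0.3 |
| violet | 20.0 | 12.0 | 0.4 |
| blue | 3.00 | 4.1 | 0 |
| blue | 6.00 | 6.7 | 0.5 |
| blue | 12.0 | 10.1 | 0.1 |
| blue | 25.0 | 12.8 | 0.5 |
| blue | 40.0 | 13.6 | 0.1 |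

(scatter of a reading: 0.3 percentage points)

- free catalyst is single-handed; left-handed substrate and right-handed substrate are mirror images of each other, charged as a racemate, each of them at the stated concentration
- the numbers in the tables scatter with a standard deviation of 0.3 percentage points
- an excess is below zero if the other one leads

1. which of the two ends with the higher excess of left-handed product over right-handed product ("neither" if they lie within 2 percentage points) (Tuesday's / Friday's / neither)
2. excess of left-handed product over right-handed product at the end, Tuesday's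
3. excess of left-handed product over right-handed product at the end, Friday's

**Leak ratio.** I sum the right-handed readings of the violet run and divide by the sum of its left-handed readings: s = 0.0369. This s is the leak ratio, the inverse of the selectivity between the two products. The excess is one minus s over one plus s, for the violet run's readings 92.9%. Right-handed readings sit close to the scatter of 0.3 percentage points, so s is rough.

**Time ladder.** By 2.00 min the violet run already holds half of its last left-handed reading. By 10.0 min it holds nearly all of it. The asked times, 30 min for Tuesday's and 50 min for Friday's, are longer than that, so I expect both flasks, at the violet run's 70 °C, to stand flat at the end.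

**What moves s.** From the grey run to the blue run, both at 55 °C, impurity rises from 21 mM to 59 mM. The last left-handed reading falls from 18.6% to 13.6%, yet s barely moves, from 0.0267 to 0.0254. Pooled, those two runs give 0.0262, lower than the violet run's s. So I give Tuesday's and Friday's the same s and the same excess, 92.9%, a gap inside the margin of 2 points.

**Forecast, flask.** The forecast, above my figure, gives 94.5% for Tuesday's and 93.5% for Friday's and answers neither: “These lie within 2 points, so neither leads”. The flasks give 93.1% for Tuesday's and 93.6% for Friday's, so the answer is neither.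

    free catalyst + left-handed substrate ⇌ catalyst intermediate A (K = 12.0 M⁻¹, k = 750 M⁻¹ min⁻¹, Ea = 40.0 kJ mol⁻¹, ΔH = −54.0 kJ mol⁻¹)
    free catalyst + right-handed substrate ⇌ catalyst intermediate B (K = 0.800 M⁻¹, k = 56.0 M⁻¹ min⁻¹, Ea = 59.0 kJ mol⁻¹, ΔH = −25.0 kJ mol⁻¹)
    partner + catalyst intermediate A → free catalyst + left-handed product (k = 3.20 M⁻¹ min⁻¹, Ea = 77.0 kJ mol⁻¹)
    partner + catalyst intermediate B → free catalyst + right-handed product (k = 1.40 M⁻¹ min⁻¹, Ea = 83.0 kJ mol⁻¹)
    partner → decomposed reagent (k = 0.180 min⁻¹, Ea = 101 kJ mol⁻¹)
    free catalyst + impurity → spent catalyst (k = 74.0 M⁻¹ min⁻¹, Ea = 61.0 kJ mol⁻¹)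
    (constants at 70 °C)

**Hotter neighbour.** At the end Tuesday's holds 14.8% left-handed product and Friday's 8.85%, yet s is 0.0359 and 0.0333. The neighbour is Tuesday's flask at 95 °C. Between the two temperatures of the runs the s read from the readings grew by a rough factor 1.41. Carrying that same growth per degree on to the neighbour gives an estimated s = 0.0654 and an excess of 87.7%. The neighbour holds 7.43% left-handed product and 0.550% right-handed product, so s = 0.0740, and its excess is 86.2%.

The numbers in the tables are simulated with made-up constants; noise was put on by code.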